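A direct plan would condense 2′,6′-dihydroxy-4′-methoxyacetophenone A1 with 3-(benzyloxy)-4-hydroxybenzaldehyde A2 to the chalcone A3. It would then close ring C with alkaline peroxide (Algar–Flynn–Oyamada) to give 3′-O-benzylrhamnetin A4, sulfate the three free OH groups of A4 with an amine·SO3 complex to the trisulfate A5, and end with hydrogenolysis of the benzyl ether of A5.
- The aldol condensation of the unprotected partners would be weak. In strong base A2 would be a 4-oxidobenzaldehyde (a vinylogous carboxylate, barely electrophilic), A1 a polyanion, and any A3 formed would drift to the 5-hydroxyflavanone.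
- The oxidative ring closure of A3 to A4 would be weak. With an oxygen at C6′ of the chalcone, the closure would be left to chance between 5-exo (aurone, the usual outcome) and 6-endo (flavonol), and H2O2/NaOH would also attack the free 4-hydroxystyryl unit.
- The exhaustive sulfation of A4 to A5 would be weak. The 5-OH, chelated to C4=O, would react only under forcing conditions that already endanger the 3-O-sulfate. Under-sulfated salts would be hard to separate, and the precious salt A5 would still face one more step.

**Plan of the new route**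
- Cuts: first the three sulfate monoesters go back to neutral 2,2,2-trichloroethyl (TCE) sulfate diesters and O3′–H to a benzyl ether; then the bond C2–C1′ between rings C and B is cut; then, in the B-ring-free chromone, C3–O3 and the one-carbon unit C2 (bonds O1–C2 and C2–C3).
- Enabling feature: in ring C the atoms O3–C3=C2 form an enol whose carbon end C2 is a donor. C1′ of ring B lies para to O4′ and is a donor too, so C2–C1′ joins carbons of like polarity; it is made by reversing C1′ as the aryl ligand of lead(IV).
- Ring order: ring A is bought, ring C is closed on it (step 2), and ring B is attached last as a finished fragment (step 7). No chalcone is involved and no ring is closed by oxidation.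
- O5 is sulfated first, on the symmetric 2,6-dihydroxyaryl ketone, where chelation of the second OH secures mono-selectivity instead of opposing the reaction. O4′ is sulfated on the ring-B fragment, and O3–H is the only OH left after the coupling.
- No aldol of polyphenolates, no 5-exo/6-endo competition and no exhaustive amine·SO3 sulfation occur. All intermediates are neutral, and the only salt is the target, set free together with O3′–H in one reductive step.

Key step: step 7

Assumption: the target is planar and has no stereocentre, so no enantiomer question arises; it would be isolated as the trisodium salt after ion exchange and is written as the free acid, as in the target formula.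

Step 1
Reactants: 1 2′,6′-dihydroxy-4′-methoxyacetophenone
Product: 2 2-acetyl-3-hydroxy-5-methoxyphenyl 2,2,2-trichloroethyl sulfate
Conditions: Cl3CCH2OSO2Cl (1.0 equiv), Et3N (1.1 equiv), DMAP (10 mol %), CH2Cl2, −20 to 0 °C
Reagents that add atoms: 2,2,2-trichloroethyl chlorosulfate, O=S(=O)(Cl)OCC(Cl)(Cl)Cl
Why: Phenol sulfation with a chlorosulfate ester (a sulfonylation-type O–S bond formation); the two OH groups are equivalent and only one at a time is chelated to the acetyl C=O, so the first should react readily, after which the remaining OH is locked in the hydrogen bond and the reaction should stop at the monoester.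

Step 2
Reactants: 2 2-acetyl-3-hydroxy-5-methoxyphenyl 2,2,2-trichloroethyl sulfate
Product: 4 7-methoxy-4-oxo-4H-chromen-5-yl 2,2,2-trichloroethyl sulfate, via enaminone 3 (not isolated)
Conditions: Me2NCH(OMe)2 (1.5 equiv), toluene, 85 °C; evaporate; conc. HCl, CH2Cl2, 40 °C
Reagents that add atoms: N,N-dimethylformamide dimethyl acetal, COC(OC)N(C)C
Why: Enaminone route to chromones: condensation at the acetyl CH3 adds the carbon that becomes C2, and acid-induced 6-endo addition–elimination of the chelated OH (loss of dimethylamine) closes ring C, in neutral and then acidic media that a TCE sulfate should tolerate.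

Step 3
Reactants: 4 7-methoxy-4-oxo-4H-chromen-5-yl 2,2,2-trichloroethyl sulfate
Product: 6 3-hydroxy-7-methoxy-4-oxo-4H-chromen-5-yl 2,2,2-trichloroethyl sulfate, via 2,3-epoxychromanone 5 (not isolated)
Conditions: dimethyldioxirane (acetone solution, 2–3 equiv), CH2Cl2, 0 °C to rt; evaporate; TsOH·H2O (5 mol %), CH2Cl2, rt
Reagents that add atoms: dimethyldioxirane, CC1(C)OO1
Why: Dioxirane epoxidation of the enol-ether bond C2=C3, then acid-catalysed opening at the acetal carbon C2 with loss of H3 (the standard flavone-to-flavonol oxidation), should install O3 under neutral conditions; the two stereocentres of the racemic cis-epoxide 5 vanish on isomerisation.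

Step 4
Reactants: 7 2-(benzyloxy)phenol
Product: 8 2-(benzyloxy)-4-bromophenol
Conditions: NBS (1.0 equiv), MeCN, 0 °C
Reagents that add atoms: N-bromosuccinimide, O=C1CCC(=O)N1Br
Why: Electrophilic aromatic bromination: the free OH is the stronger donor, so substitution should go para to it (as with guaiacol), which marks the future C1′ and fixes O4′ as the free OH and O3′ as the benzyl ether.

Step 5
Reactants: 8 2-(benzyloxy)-4-bromophenol
Product: 9 [3-(benzyloxy)-4-hydroxyphenyl]boronic acid
Conditions: B2(OH)4 (1.5 equiv), XPhos Pd G2 (1 mol %), XPhos (2 mol %), KOAc (3 equiv), EtOH, 80 °C; aq. work-up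
Reagents that add atoms: tetrahydroxydiboron, OB(O)B(O)O
Why: Miyaura-type borylation with tetrahydroxydiboron should give the free boronic acid directly and is known to tolerate free phenols and benzyl ethers.

Step 6
Reactants: 9 [3-(benzyloxy)-4-hydroxyphenyl]boronic acid
Product: 10 [3-(benzyloxy)-4-{[(2,2,2-trichloroethoxy)sulfonyl]oxy}phenyl]boronic acid
Conditions: Cl3CCH2OSO2Cl (1.3 equiv), Et3N (1.5 equiv), DMAP (10 mol %), THF, 0 °C to rt; 1 M HCl wash, crystallisation
Reagents that add atoms: 2,2,2-trichloroethyl chlorosulfate, O=S(=O)(Cl)OCC(Cl)(Cl)Cl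
Why: Same chlorosulfate sulfation as in step 1: the phenoxide is the only competent nucleophile, any transient B–O sulfation should revert in the aqueous acid work-up, and the sulfate diester also serves as the protecting group of O4′.

Step 7
Reactants: 6 3-hydroxy-7-methoxy-4-oxo-4H-chromen-5-yl 2,2,2-trichloroethyl sulfate; 10 [3-(benzyloxy)-4-{[(2,2,2-trichloroethoxy)sulfonyl]oxy}phenyl]boronic acid
Product: 13 2-[3-(benzyloxy)-4-{[(2,2,2-trichloroethoxy)sulfonyl]oxy}phenyl]-3-hydroxy-7-methoxy-4-oxo-4H-chromen-5-yl 2,2,2-trichloroethyl sulfate, via aryllead triacetate 11 (not isolated), via chromane-3,4-dione tautomer 12 (not isolated)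
Conditions: 10 (1.05 equiv), Pb(OAc)4 (1.0 equiv), Hg(OAc)2 (10 mol %), CHCl3, 40 °C then rt; then 6 (1.05 equiv), pyridine (3.3 equiv), CHCl3, 40–60 °C
Reagents that add atoms: none
Why: Proposed new method: Hg(II)-catalysed boron-to-lead exchange turns C1′, natively a donor carbon para to O4′, into the electrophilic aryl ligand of 11; the enolic O3–H of 6 then displaces an acetate on lead, and ligand coupling within this O3–Pb(IV)–aryl species should deliver the aryl group to the adjacent enol carbon C2 with reduction to Pb(II), giving dione 12, which enolises at once to the conjugated flavonol 13. The closest known reaction type is the Pinhey arylation, established for the enol carbon of 4-hydroxycoumarins and β-dicarbonyl compounds and for the ortho carbon of phenols, but not for C2–H of a 3-hydroxychromone (the enol of an α-diketone). No ring is closed: ring B is joined to the finished A/C bicycle through the single bond C2–C1′, and the only new stereocentre (C2 of 12) is erased on enolisation, so nothing has to be controlled. Site selectivity on the chromone is secured because O3–H is the only OH present (O5 is a sulfate diester, O7 a methyl ether), so lead can bind only next to C2, the only unsubstituted enol carbon; on ring B the site is fixed ipso by the C–B bond. C- rather than O-arylation is the normal course of lead(IV) ligand coupling. A second arylation at C2 should be held back by making the lead reagent limiting and by the loss of B-ring conjugation that it would cost.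

Step 8
Reactants: 13 2-[3-(benzyloxy)-4-{[(2,2,2-trichloroethoxy)sulfonyl]oxy}phenyl]-3-hydroxy-7-methoxy-4-oxo-4H-chromen-5-yl 2,2,2-trichloroethyl sulfate
Product: 14 3′-O-benzylrhamnetin 3,5,4′-tris(2,2,2-trichloroethyl sulfate)
Conditions: Cl3CCH2OSO2Cl (1.5 equiv), Et3N (1.6 equiv), DMAP (10 mol %), THF, 0 °C to rt
Reagents that add atoms: 2,2,2-trichloroethyl chlorosulfate, O=S(=O)(Cl)OCC(Cl)(Cl)Cl
Why: Same chlorosulfate sulfation: the acidic enolic O3–H is the only OH left, so there is no selectivity question, and the neutral triester can be purified on silica.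

Step 9
Reactants: 14 3′-O-benzylrhamnetin 3,5,4′-tris(2,2,2-trichloroethyl sulfate)
Product: 15 rhamnetin 3,5,4′-tri-O-sulfate
Conditions: 10 % Pd/C, HCO2NH4 (excess), MeOH, rt; Celite; Dowex 50W (Na+), C18
Reagents that add atoms: none
Why: Catalytic transfer hydrogenolysis: reductive fragmentation of each trichloroethyl ester (loss of chloride and 1,1-dichloroethene) should free the sulfate monoesters and the benzyl ether should be cleaved in the same operation, in a buffered, near-neutral medium in which aryl sulfates, the tetrasubstituted C2=C3 bond and the aryl methyl ether are stable.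

**Compound list**
1 | 2′,6′-dihydroxy-4′-methoxyacetophenone | CC(=O)c1c(O)cc(OC)cc1O | starting material
2 | 2-acetyl-3-hydroxy-5-methoxyphenyl 2,2,2-trichloroethyl sulfate | CC(=O)c1c(O)cc(OC)cc1OS(=O)(=O)OCC(Cl)(Cl)Cl | intermediate
3 | 2-[(2E)-3-(dimethylamino)prop-2-enoyl]-3-hydroxy-5-methoxyphenyl 2,2,2-trichloroethyl sulfate (enaminone) | CN(C)/C=C/C(=O)c1c(O)cc(OC)cc1OS(=O)(=O)OCC(Cl)(Cl)Cl | intermediate
4 | 7-methoxy-4-oxo-4H-chromen-5-yl 2,2,2-trichloroethyl sulfate | COc1cc(OS(=O)(=O)OCC(Cl)(Cl)Cl)c2c(=O)ccoc2c1 | intermediate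
5 | cis-2,3-epoxy-7-methoxy-4-oxochroman-5-yl 2,2,2-trichloroethyl sulfate (racemic, one enantiomer drawn) | COc1cc(OS(=O)(=O)OCC(Cl)(Cl)Cl)c2C(=O)[C@H]3O[C@H]3Oc2c1 | intermediate
6 | 3-hydroxy-7-methoxy-4-oxo-4H-chromen-5-yl 2,2,2-trichloroethyl sulfate | COc1cc(OS(=O)(=O)OCC(Cl)(Cl)Cl)c2c(=O)c(O)coc2c1 | intermediate
7 | 2-(benzyloxy)phenol | Oc1ccccc1OCc1ccccc1 | starting material
8 | 2-(benzyloxy)-4-bromophenol | Oc1ccc(Br)cc1OCc1ccccc1 | intermediate
9 | [3-(benzyloxy)-4-hydroxyphenyl]boronic acid | OB(O)c1ccc(O)c(OCc2ccccc2)c1 | intermediate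
10 | [3-(benzyloxy)-4-{[(2,2,2-trichloroethoxy)sulfonyl]oxy}phenyl]boronic acid | OB(O)c1ccc(OS(=O)(=O)OCC(Cl)(Cl)Cl)c(OCc2ccccc2)c1 | intermediate
11 | [3-(benzyloxy)-4-{[(2,2,2-trichloroethoxy)sulfonyl]oxy}phenyl]lead(IV) triacetate | CC(=O)O[Pb](OC(C)=O)(OC(C)=O)c1ccc(OS(=O)(=O)OCC(Cl)(Cl)Cl)c(OCc2ccccc2)c1 | intermediate
12 | 2-aryl-7-methoxy-3,4-dioxochroman-5-yl 2,2,2-trichloroethyl sulfate, keto tautomer of 13 (racemic at C2, not controlled) | COc1cc(OS(=O)(=O)OCC(Cl)(Cl)Cl)c2C(=O)C(=O)C(c3ccc(OS(=O)(=O)OCC(Cl)(Cl)Cl)c(OCc4ccccc4)c3)Oc2c1 | intermediate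
13 | 2-[3-(benzyloxy)-4-{[(2,2,2-trichloroethoxy)sulfonyl]oxy}phenyl]-3-hydroxy-7-methoxy-4-oxo-4H-chromen-5-yl 2,2,2-trichloroethyl sulfate | COc1cc(OS(=O)(=O)OCC(Cl)(Cl)Cl)c2c(=O)c(O)c(-c3ccc(OS(=O)(=O)OCC(Cl)(Cl)Cl)c(OCc4ccccc4)c3)oc2c1 | intermediate
14 | 3′-O-benzylrhamnetin 3,5,4′-tris(2,2,2-trichloroethyl sulfate) | COc1cc(OS(=O)(=O)OCC(Cl)(Cl)Cl)c2c(=O)c(OS(=O)(=O)OCC(Cl)(Cl)Cl)c(-c3ccc(OS(=O)(=O)OCC(Cl)(Cl)Cl)c(OCc4ccccc4)c3)oc2c1 | intermediate
15 | rhamnetin 3,5,4′-tri-O-sulfate | COc1cc(OS(=O)(=O)O)c2c(=O)c(OS(=O)(=O)O)c(-c3ccc(OS(=O)(=O)O)c(O)c3)oc2c1 | target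

Total steps: 9. Longest linear sequence: 6 (steps 1, 2, 3, 7, 8, 9; the ring-B branch 4, 5, 6, 7, 8, 9 is equally long).

**Steps most likely to fail**

1. **Step 7.**
   - What may go wrong: the O3/O4 chelate may hold lead(IV) in a geometry from which ligand coupling is slow. O-arylation or a second arylation at C2 may compete. Incomplete boron–lead exchange may leave lead tetraacetate that oxidises the enol.
   - Fallback: it sets out from 6 and reverses the polarity of C2 instead of C1′, by known chemistry. Electrophilic iodination of the enol carbon (N-iodosuccinimide, MeCN, 0 °C, the halogenation known for 3-hydroxy-4-pyranones next to the OH) should give 3-hydroxy-2-iodo-7-methoxy-4-oxo-4H-chromen-5-yl 2,2,2-trichloroethyl sulfate F1. Suzuki–Miyaura coupling of F1 with boronic acid 10 (Pd(OAc)2/SPhos, K3PO4, THF–H2O, rt to 40 °C) comes back to the route at 13.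

2. **Step 3.**
   - What may go wrong: the epoxidation may be too slow, because C2=C3 is deactivated by C4=O and by the 5-sulfate. Long exposure may then over-oxidise the enol product or ring A.
   - Fallback: it sets out from enaminone 3, isolated after the first stage of step 2, and brings O3 in before ring C is closed. Thermal α-C–H acyloxylation and annulation of the o-hydroxyaryl enaminone with dibenzoyl peroxide (MeCN, 80 °C) should give 3-(benzoyloxy)-7-methoxy-4-oxo-4H-chromen-5-yl 2,2,2-trichloroethyl sulfate F2. Acid methanolysis of the enol ester (HCl, MeOH, 40 °C) comes back to the route at 6.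

3. **Step 9.**
   - What may go wrong: stepwise hydrodechlorination of the CCl3 groups may leave esters that no longer fragment. Chloride may slow the catalyst so that debenzylation stalls. Early debenzylation may also allow migration of the neighbouring sulfate diester between O4′ and O3′.
   - Fallback: it sets out from 14 and separates the two events without palladium. Lewis-acid debenzylation on the neutral triester (BCl3, pentamethylbenzene, CH2Cl2, −78 °C) should give rhamnetin 3,5,4′-tris(2,2,2-trichloroethyl sulfate) F3. Fast reductive elimination with zinc (Zn dust, HCO2NH4, MeOH, rt) then comes back to the route at 15.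

**Further compounds**
F1 | step 7 | 3-hydroxy-2-iodo-7-methoxy-4-oxo-4H-chromen-5-yl 2,2,2-trichloroethyl sulfate | COc1cc(OS(=O)(=O)OCC(Cl)(Cl)Cl)c2c(=O)c(O)c(I)oc2c1
F2 | step 3 | 3-(benzoyloxy)-7-methoxy-4-oxo-4H-chromen-5-yl 2,2,2-trichloroethyl sulfate | COc1cc(OS(=O)(=O)OCC(Cl)(Cl)Cl)c2c(=O)c(OC(=O)c3ccccc3)coc2c1
F3 | step 9 | rhamnetin 3,5,4′-tris(2,2,2-trichloroethyl sulfate) | COc1cc(OS(=O)(=O)OCC(Cl)(Cl)Cl)c2c(=O)c(OS(=O)(=O)OCC(Cl)(Cl)Cl)c(-c3ccc(OS(=O)(=O)OCC(Cl)(Cl)Cl)c(O)c3)oc2c1
A1 | direct plan | 2′,6′-dihydroxy-4′-methoxyacetophenone | CC(=O)c1c(O)cc(OC)cc1O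
A2 | direct plan | 3-(benzyloxy)-4-hydroxybenzaldehyde | O=Cc1ccc(O)c(OCc2ccccc2)c1
A3 | direct plan | (E)-3-[3-(benzyloxy)-4-hydroxyphenyl]-1-(2,6-dihydroxy-4-methoxyphenyl)prop-2-en-1-one | COc1cc(O)c(C(=O)/C=C/c2ccc(O)c(OCc3ccccc3)c2)c(O)c1
A4 | direct plan | 3′-O-benzylrhamnetin | COc1cc(O)c2c(=O)c(O)c(-c3ccc(O)c(OCc4ccccc4)c3)oc2c1
A5 | direct plan | 3′-O-benzylrhamnetin 3,5,4′-tri-O-sulfate | COc1cc(OS(=O)(=O)O)c2c(=O)c(OS(=O)(=O)O)c(-c3ccc(OS(=O)(=O)O)c(OCc4ccccc4)c3)oc2c1
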